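## Retrosynthetic overview

- Target ⇒ one-flask Br+ relay from a 2,5-trans-3-bromo-oxolane alcohol carrying the 12E-pentenyl arm: Br+ at C12/C13, O7 closes on C13 (bicyclic oxonium), the anti C9–Br reopens C10–O7 to the oxocane 9,10-bromonium ion (that of deacetyllaurencin), and 6-OH closes on C10.
- Ring order in that step: oxocane first (O7–C13, Br on C12), then oxane (O6–C10, Br on C9). These are the bonds, alkene geometries and Br+ events of laurediol → deacetyllaurencin → target.
- Bromo-oxolane ⇒ ketal-terminated 5-endo bromoetherification of (3E,6R,7R)-laurediol acetonide at the 9Z alkene (a temporary O7–C10 ring that fixes C9 and C10).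
- Laurediol ⇒ (R,R)-diepoxybutane opened at both CH2 ends by alkynyl anions: hept-4-en-1-yne (then cis semi-hydrogenation) and silylbutadiyne (then hydroxyl-directed trans reduction).

Assumption and convention: the SMILES is read as (3E,6R,7R,9S,10S,12S,13R)-9,12-dibromo-6,10:7,13-diepoxypentadec-3-en-1-yne; locants C1–C15, O6 and O7 are those of this chain throughout; (2R,2'R)-2,2'-bioxirane and Et2SBr·SbCl5Br are taken as purchasable.

## Route

Step 1
Reactants: 1 (E)-1-bromopent-2-ene; 2 ethynylmagnesium bromide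
Product: 3 (E)-hept-4-en-1-yne
Conditions: CuCl (5 mol%), THF, 0 → 50 °C
Reagents that add atoms: none
Why: Cu-catalysed SN2 coupling of an alkynyl Grignard reagent with a primary allylic bromide gives the skipped enyne with the E alkene retained; no stereocentre is formed.

Step 2
Reactants: 3 (E)-hept-4-en-1-yne; 4 (2R,2'R)-2,2'-bioxirane
Product: 6 (1R,6E)-1-[(2R)-oxiran-2-yl]non-6-en-3-yn-1-ol, via lithium heptenynide 5 (not isolated)
Conditions: n-BuLi, THF, −78 °C; then BF3·OEt2, 4 (2.5 equiv), −78 °C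
Reagents that add atoms: none
Why: Yamaguchi-type BF3-assisted alkynylation opens one epoxide of the C2-symmetric bis-epoxide at its CH2 terminus (SN2), so C6 and C7 keep the R configurations bought with 4, and the excess of 4 keeps double opening low.

Step 3
Reactants: 6 (1R,6E)-1-[(2R)-oxiran-2-yl]non-6-en-3-yn-1-ol
Product: 7 (1R,3Z,6E)-1-[(2R)-oxiran-2-yl]nona-3,6-dien-1-ol
Conditions: H2 (1 atm), Pd/CaCO3 poisoned with Pb(OAc)2, quinoline, EtOAc, rt
Reagents that add atoms: none
Why: Lindlar-type syn semi-hydrogenation of the only alkyne sets the 9Z alkene, while the epoxide, the alcohol and the 12E alkene are inert.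

Step 4
Reactants: 7 (1R,3Z,6E)-1-[(2R)-oxiran-2-yl]nona-3,6-dien-1-ol; 8 1,4-bis(trimethylsilyl)buta-1,3-diyne
Product: 10 (6R,7R,9Z,12E)-1-(trimethylsilyl)pentadeca-9,12-diene-1,3-diyne-6,7-diol, via lithium silylbutadiynide 9 (not isolated)
Conditions: 8, MeLi·LiBr, THF, 0 °C → rt; then 7, BF3·OEt2, −78 °C (3 equiv of 9)
Reagents that add atoms: none
Why: Mono-desilylation of 8 by MeLi gives the diynyl lithium, which opens the remaining epoxide at C5 by the same BF3-assisted SN2 alkynylation (the low temperature suppresses Payne rearrangement of the epoxy alkoxide); no stereocentre is touched.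

Step 5
Reactants: 10 (6R,7R,9Z,12E)-1-(trimethylsilyl)pentadeca-9,12-diene-1,3-diyne-6,7-diol
Product: 12 (3E,6R,7R,9Z,12E)-pentadeca-3,9,12-trien-1-yne-6,7-diol, via silyl enyne diol 11 (not isolated)
Conditions: LiAlH4, THF, 0 °C → rt; then MeOH, rt; aq. KNa tartrate
Reagents that add atoms: none
Why: Alkoxide-directed trans-hydroalumination (LiAlH4 reduction of a homopropargylic diynol) reduces only the activated C3≡C4 bond of the conjugated diyne to the 3E alkene, and the methoxide formed on quenching cleaves the alkynyl C–Si bond.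

Step 6
Reactants: 12 (3E,6R,7R,9Z,12E)-pentadeca-3,9,12-trien-1-yne-6,7-diol
Product: 13 (4R,5R)-2,2-dimethyl-4-[(2Z,5E)-octa-2,5-dien-1-yl]-5-[(2E)-pent-2-en-4-yn-1-yl]-1,3-dioxolane
Conditions: 2,2-dimethoxypropane, pyridinium p-toluenesulfonate (5 mol%), CH2Cl2, rt
Reagents that add atoms: 2,2-dimethoxypropane COC(C)(C)OC
Why: Acid-catalysed transketalisation of the threo-1,2-diol gives the trans-dioxolane with both stereocentres unchanged.

Step 7
Reactants: 13 (4R,5R)-2,2-dimethyl-4-[(2Z,5E)-octa-2,5-dien-1-yl]-5-[(2E)-pent-2-en-4-yn-1-yl]-1,3-dioxolane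
Product: 16 (3E,6R,7R,9S,10S,12E)-9-bromo-7,10-epoxypentadeca-3,12-dien-1-yn-6-ol, via ketal oxonium salt 14 (not isolated), via oxocarbenium salt 15 (not isolated)
Conditions: Et2SBr·SbCl5Br (1.0 equiv), MeNO2, −25 °C, 10 min; then aq. NaHCO3, rt
Reagents that add atoms: bromodiethylsulfonium bromopentachloroantimonate CC[S+](Br)CC.Cl[Sb-](Cl)(Cl)(Cl)(Cl)Br
Why: Proposed new method: Br+ (shuttled reversibly between the two isolated alkenes by Et2S) is funnelled into the 9Z alkene because only there can the proximal ketal oxygen O7 close a five-membered ring (5-endo at C10, anti to Br; attack by O6 would need a bridged oxonium) to a cis-fused bicyclic oxonium in which the pentenyl arm and Br sit on the convex face away from the ketal methyl groups, which sets 9S and 10S trans to C6; the oxonium then sheds the isopropylidene as an oxocarbenium ion that water hydrolyses to the free 6-OH; the closest known reactions are haloetherifications of alkenyl acetonides that end with loss of acetone, 5-endo halocyclisation of homoallylic alcohols, and bromonium capture by ether oxygen with this reagent.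

Step 8
Reactants: 16 (3E,6R,7R,9S,10S,12E)-9-bromo-7,10-epoxypentadeca-3,12-dien-1-yn-6-ol
Product: 19 (3E,6R,7R,9S,10S,12S,13R)-9,12-dibromo-6,10:7,13-diepoxypentadec-3-en-1-yne, via dibromo bicyclic oxonium salt 17 (not isolated), via oxocane bromonium salt 18 (not isolated)
Conditions: Et2SBr·SbCl5Br (1.1 equiv), MeNO2, −25 → 0 °C; cold aq. NaHCO3
Reagents that add atoms: bromodiethylsulfonium bromopentachloroantimonate CC[S+](Br)CC.Cl[Sb-](Cl)(Cl)(Cl)(Cl)Br
Why: Proposed new method: Br+ on the 12E alkene is captured 5-endo at C13 by the oxolane oxygen (anti addition with ethyl on the convex face of the cis-fused oxonium, giving 12S and 13R), the C9–Br bond, antiperiplanar to C10–O7 because it was installed by anti addition, then displaces O7 from C10 to give the oxocane 9,10-bromonium ion on the face opposite the C6 arm, and 6-OH opens it at C10 (6-endo, anti) with overall retention at C10, the only irreversible exit from the cation manifold; the closest known reactions are the bromonium-induced ring expansion of oxolanes to oxocanes through bicyclic oxonium ions with this reagent and the transannular bromoetherification of a hydroxy-oxocene, whose bromonium ion is this same intermediate.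

## Compound list

1 | (E)-1-bromopent-2-ene | CC/C=C/CBr | starting material
2 | ethynylmagnesium bromide | C#C[Mg]Br | starting material
3 | (E)-hept-4-en-1-yne | C#CC/C=C/CC | intermediate
4 | (2R,2'R)-2,2'-bioxirane, i.e. (R,R)-1,2:3,4-diepoxybutane | C1O[C@H]1[C@H]1CO1 | starting material
5 | lithium (E)-hept-4-en-1-yn-1-ide | [Li]C#CC/C=C/CC | intermediate
6 | (1R,6E)-1-[(2R)-oxiran-2-yl]non-6-en-3-yn-1-ol | C1O[C@H]1[C@H](O)CC#CC/C=C/CC | intermediate
7 | (1R,3Z,6E)-1-[(2R)-oxiran-2-yl]nona-3,6-dien-1-ol | C1O[C@H]1[C@H](O)C/C=C\C/C=C/CC | intermediate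
8 | 1,4-bis(trimethylsilyl)buta-1,3-diyne | C[Si](C)(C)C#CC#C[Si](C)(C)C | starting material
9 | lithium 4-(trimethylsilyl)buta-1,3-diyn-1-ide | [Li]C#CC#C[Si](C)(C)C | intermediate
10 | (6R,7R,9Z,12E)-1-(trimethylsilyl)pentadeca-9,12-diene-1,3-diyne-6,7-diol | C[Si](C)(C)C#CC#CC[C@@H](O)[C@H](O)C/C=C\C/C=C/CC | intermediate
11 | (3E,6R,7R,9Z,12E)-1-(trimethylsilyl)pentadeca-3,9,12-trien-1-yne-6,7-diol | C[Si](C)(C)C#C/C=C/C[C@@H](O)[C@H](O)C/C=C\C/C=C/CC | intermediate
12 | (3E,6R,7R,9Z,12E)-pentadeca-3,9,12-trien-1-yne-6,7-diol, (3E)-laurediol | C#C/C=C/C[C@@H](O)[C@H](O)C/C=C\C/C=C/CC | intermediate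
13 | (4R,5R)-2,2-dimethyl-4-[(2Z,5E)-octa-2,5-dien-1-yl]-5-[(2E)-pent-2-en-4-yn-1-yl]-1,3-dioxolane | C#C/C=C/C[C@H]1OC(C)(C)O[C@@H]1C/C=C\C/C=C/CC | intermediate
14 | cis-fused dioxolane–oxolane oxonium bromopentachloroantimonate (O7 bonded to C7, C10 and CMe2; 9S-Br, 10S) | C#C/C=C/C[C@H]1OC(C)(C)[O+]2[C@@H]1C[C@H](Br)[C@@H]2C/C=C/CC.Cl[Sb-](Cl)(Cl)(Cl)(Cl)Br | intermediate
15 | O6-(propan-2-ylidene)oxonium bromopentachloroantimonate of the bromo-oxolane | C#C/C=C/C[C@@H]([O+]=C(C)C)[C@H]1C[C@H](Br)[C@H](C/C=C/CC)O1.Cl[Sb-](Cl)(Cl)(Cl)(Cl)Br | intermediate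
16 | (3E,6R,7R,9S,10S,12E)-9-bromo-7,10-epoxypentadeca-3,12-dien-1-yn-6-ol, i.e. (1R,3E)-1-[(2R,4S,5S)-4-bromo-5-[(2E)-pent-2-en-1-yl]oxolan-2-yl]hex-3-en-5-yn-1-ol | C#C/C=C/C[C@@H](O)[C@H]1C[C@H](Br)[C@H](C/C=C/CC)O1 | intermediate
17 | 9,12-dibromo bicyclic oxonium bromopentachloroantimonate (O7 bonded to C7, C10 and C13; two cis-fused five-membered rings) | C#C/C=C/C[C@@H](O)[C@H]1C[C@H](Br)[C@@H]2C[C@H](Br)[C@@H](CC)[O+]12.Cl[Sb-](Cl)(Cl)(Cl)(Cl)Br | intermediate
18 | 12-bromo-7,13-epoxy oxocane 9,10-bromonium bromopentachloroantimonate (Br+ bridging C9 and C10, anti to the C6 arm) | C#C/C=C/C[C@@H](O)[C@H]1C[C@@H]2[Br+][C@@H]2C[C@H](Br)[C@@H](CC)O1.Cl[Sb-](Cl)(Cl)(Cl)(Cl)Br | intermediate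
19 | (3E,6R,7R,9S,10S,12S,13R)-9,12-dibromo-6,10:7,13-diepoxypentadec-3-en-1-yne (CNP0202038.1) | C#C/C=C/C[C@H]1O[C@H]2C[C@H](Br)[C@@H](CC)O[C@@H]1C[C@@H]2Br | target

## Step count and risks

Total step count: 8.
Longest linear sequence: 8 steps (1 → 3 → 6 → 7 → 10 → 12 → 13 → 16 → 19).

**Step 8 (the relay).** The oxonium salt 17 may be opened by external halide, the enyne may be brominated, or 6-OH may close on C9 instead of C10. The fallback sets out from 16 and comes back at 19, replacing the one-flask internal trapping by a stepwise passage through the isolated oxocene.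
- O6 is silylated (TBSOTf, 2,6-lutidine, CH2Cl2) to tert-butyl{[(3E,6R,7R,9S,10S,12E)-9-bromo-7,10-epoxypentadeca-3,12-dien-1-yn-6-yl]oxy}dimethylsilane F5, so the cations can no longer be trapped internally.
- Et2SBr·SbCl5Br in MeNO2 at −25 °C is followed by excess NaI, which removes the bromine anti to the oxonium C10–O7 bond (halophilic attack, as in NaI debromination of vicinal dibromides). This gives tert-butyl{[(3E,6R,7R,9Z,12S,13R)-12-bromo-7,13-epoxypentadeca-3,9-dien-1-yn-6-yl]oxy}dimethylsilane F6 beside recyclable F5.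
- Bu4NF in THF at 0 °C frees (3E,6R,7R,9Z,12S,13R)-12-bromo-7,13-epoxypentadeca-3,9-dien-1-yn-6-ol F7 (deacetyllaurencin).
- NBS in CH2Cl2 then performs the conventional transannular bromoetherification to 19.

**Step 7 (ketal-terminated 5-endo closure).** The oxocarbenium ion 15 may lose a proton to an enol ether that consumes Br+, or the ketal oxygen may react too slowly. The fallback sets out from 12 and comes back at 16, changing the terminating group from a ketal to an orthoester.
- MeC(OMe)3 with pyridinium p-toluenesulfonate gives (4R,5R)-2-methoxy-2-methyl-4-[(2Z,5E)-octa-2,5-dien-1-yl]-5-[(2E)-pent-2-en-4-yn-1-yl]-1,3-dioxolane F3.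
- The same Br+ reagent closes O7 on C10; the ring-opened cation is now a dialkoxycarbenium ion that cannot form an enol ether, and it is hydrolysed on work-up to (3E,6R,7R,9S,10S,12E)-9-bromo-7,10-epoxypentadeca-3,12-dien-1-yn-6-yl acetate F4.
- K2CO3 in MeOH gives 16.

**Step 5 (diyne to E-enyne).** Over-reduction or poor regiocontrol is possible for a homopropargylic rather than propargylic diynol. The fallback sets out from 7 and comes back at 12 through 11, building the enyne by cross-coupling instead.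
- LiC≡CH·H2NCH2CH2NH2 in DMSO opens the epoxide to (4R,5R,7Z,10E)-trideca-7,10-dien-1-yne-4,5-diol F1.
- Cp2Zr(H)Cl (excess, THF) then I2 gives (1E,4R,5R,7Z,10E)-1-iodotrideca-1,7,10-triene-4,5-diol F2.
- Sonogashira coupling with ethynyltrimethylsilane (Pd(PPh3)4, CuI, Et2NH) gives 11, and K2CO3 in MeOH gives 12.

## Further compounds

F1 | step 5 | (4R,5R,7Z,10E)-trideca-7,10-dien-1-yne-4,5-diol | C#CC[C@@H](O)[C@H](O)C/C=C\C/C=C/CC
F2 | step 5 | (1E,4R,5R,7Z,10E)-1-iodotrideca-1,7,10-triene-4,5-diol | I/C=C/C[C@@H](O)[C@H](O)C/C=C\C/C=C/CC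
F3 | step 7 | (4R,5R)-2-methoxy-2-methyl-4-[(2Z,5E)-octa-2,5-dien-1-yl]-5-[(2E)-pent-2-en-4-yn-1-yl]-1,3-dioxolane (both C2 epimers) | C#C/C=C/C[C@H]1OC(C)(OC)O[C@@H]1C/C=C\C/C=C/CC
F4 | step 7 | (3E,6R,7R,9S,10S,12E)-9-bromo-7,10-epoxypentadeca-3,12-dien-1-yn-6-yl acetate | C#C/C=C/C[C@@H](OC(C)=O)[C@H]1C[C@H](Br)[C@H](C/C=C/CC)O1
F5 | step 8 | tert-butyl{[(3E,6R,7R,9S,10S,12E)-9-bromo-7,10-epoxypentadeca-3,12-dien-1-yn-6-yl]oxy}dimethylsilane | C#C/C=C/C[C@@H](O[Si](C)(C)C(C)(C)C)[C@H]1C[C@H](Br)[C@H](C/C=C/CC)O1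
F6 | step 8 | tert-butyl{[(3E,6R,7R,9Z,12S,13R)-12-bromo-7,13-epoxypentadeca-3,9-dien-1-yn-6-yl]oxy}dimethylsilane | C#C/C=C/C[C@@H](O[Si](C)(C)C(C)(C)C)[C@H]1C/C=C\C[C@H](Br)[C@@H](CC)O1
F7 | step 8 | (3E,6R,7R,9Z,12S,13R)-12-bromo-7,13-epoxypentadeca-3,9-dien-1-yn-6-ol (deacetyllaurencin) | C#C/C=C/C[C@@H](O)[C@H]1C/C=C\C[C@H](Br)[C@@H](CC)O1
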